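**Plan**
- Retrosynthetic cuts, in order: the two O-protecting groups (3-O-benzyl, 5-O-MOM), then the ring C ether bond O1–C8a, then C3–C4 (aldol plus oxidation), then C4–C4a (formyl carbon onto ring A) and C2–C1' (ring B onto a benzyloxyacetyl unit).
- Enabling feature: O1 is bonded to C8a, the ring A carbon between C4a (which carries the C4 carbonyl) and the methoxylated C8. A bromine at C8a, ortho to the acyl group, is the only leaving group on ring A, so it alone decides which oxygen-flanked side of C4a becomes the ring ether.
- Forward: rings A and B are bought intact. The bonds C2–C1', C4–C4a and C3–C4 join them into a 2-benzyloxy-1,3-diketone. Ring C is the only ring made and closes by copper-catalysed O-arylation, followed by two deprotections.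
- Stereochemistry: the target is achiral. The stereocentres of the aldol adduct and of the diketone are erased by oxidation and enolisation, so nothing has to be controlled.

Key step: step 8

Remark on the chemistry: diketone 17 is drawn as the diketo tautomer (racemic at the central carbon, in equilibrium with its enols) and aldol adduct 16 is carried on as a mixture of diastereomers; neither affects the route. Flavone numbering (O1, C2, C3, C4, C4a, C5–C8, C8a, C1') is used throughout.

Step 1
Reactants: 1 3-bromo-4,5-dimethoxybenzaldehyde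
Product: 3 3-bromo-4,5-dimethoxyphenol, via aryl formate 2 (not isolated)
Conditions: mCPBA, CH2Cl2, 0 °C → rt; aq. NaHCO3 wash; crude formate, K2CO3 (cat.), MeOH, rt
Reagents that add atoms: 3-chloroperoxybenzoic acid (mCPBA), O=C(OO)c1cccc(Cl)c1
Why: Baeyer–Villiger (Dakin-type) oxidation, in which the aryl group, made electron-rich by the para methoxy group, migrates in preference to hydrogen in the Criegee adduct; the formate is then cleaved by carbonate-catalysed methanolysis without touching the aryl bromide or the methyl ethers.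

Step 2
Reactants: 3 3-bromo-4,5-dimethoxyphenol
Product: 4 1-bromo-2,3-dimethoxy-5-(methoxymethoxy)benzene
Conditions: MOMCl, K2CO3, DMF, 0 °C → rt
Reagents that add atoms: chloromethyl methyl ether (MOMCl), COCCl
Why: Williamson-type O-alkylation of the phenoxide by the reactive α-chloro ether gives an acetal that survives bases and organolithiums and later directs the metalation.

Step 3
Reactants: 4 1-bromo-2,3-dimethoxy-5-(methoxymethoxy)benzene
Product: 7 2-bromo-3,4-dimethoxy-6-(methoxymethoxy)benzaldehyde, via aryllithium 5 (not isolated), via lithium hemiaminal alkoxide 6 (not isolated)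
Conditions: LiN(i-Pr)2 (1.05 equiv), THF, −78 °C; DMF, −78 → 0 °C; H2O quench
Reagents that add atoms: N,N-dimethylformamide, CN(C)C=O
Why: Directed ortho-metalation followed by formylation with DMF: the hydrogen between Br and OMOM is the most acidic on the ring (inductive effect of bromine plus lithium coordination by the acetal oxygens), the amide base deprotonates without bromine–lithium exchange, and −78 °C keeps the ortho-bromoaryllithium from losing LiBr.

Step 4
Reactants: 8 benzyloxyacetyl chloride
Product: 9 2-(benzyloxy)-N-methoxy-N-methylacetamide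
Conditions: MeNH(OMe)·HCl, K2CO3, CH2Cl2/H2O, 0 °C → rt
Reagents that add atoms: N,O-dimethylhydroxylamine hydrochloride, CNOC.Cl
Why: Schotten–Baumann acylation of the amine by the acid chloride under biphasic carbonate conditions gives the Weinreb amide.

Step 5
Reactants: 10 5-bromo-1,2,3-trimethoxybenzene; 9 2-(benzyloxy)-N-methoxy-N-methylacetamide
Product: 13 2-(benzyloxy)-1-(3,4,5-trimethoxyphenyl)ethan-1-one, via 3,4,5-trimethoxyphenyllithium 11 (not isolated), via lithium tetrahedral adduct 12 (not isolated)
Conditions: n-BuLi, THF, −78 °C; then 9, −78 → 0 °C; H2O quench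
Reagents that add atoms: none
Why: Bromine–lithium exchange followed by Weinreb ketone synthesis; the chelated tetrahedral adduct does not collapse until work-up, so one aryl group is delivered and the ketone is not attacked again.

Step 6
Reactants: 13 2-(benzyloxy)-1-(3,4,5-trimethoxyphenyl)ethan-1-one; 7 2-bromo-3,4-dimethoxy-6-(methoxymethoxy)benzaldehyde
Product: 16 2-(benzyloxy)-3-[2-bromo-3,4-dimethoxy-6-(methoxymethoxy)phenyl]-3-hydroxy-1-(3,4,5-trimethoxyphenyl)propan-1-one (racemic mixture of diastereomers), via lithium enolate 14 (not isolated), via lithium aldolate 15 (not isolated)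
Conditions: LiN(SiMe3)2 (1.1 equiv), THF, −78 °C; then 7, −78 °C; AcOH quench at −78 °C
Reagents that add atoms: none
Why: Aldol addition of the chelated lithium enolate of the α-benzyloxy ketone to the non-enolisable aldehyde; the two new stereocentres form without control and are both removed later (C4 by oxidation in step 7, C3 on ring closure in step 8), and the cold acetic acid quench guards against retro-aldol reversal.

Step 7
Reactants: 16 the aldol adduct
Product: 17 2-(benzyloxy)-1-[2-bromo-3,4-dimethoxy-6-(methoxymethoxy)phenyl]-3-(3,4,5-trimethoxyphenyl)propane-1,3-dione (racemic, enolisable)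
Conditions: Dess–Martin periodinane (1.3 equiv), CH2Cl2, 0 °C → rt
Reagents that add atoms: none
Why: Dess–Martin oxidation of the secondary benzylic alcohol runs under nearly neutral, non-aqueous conditions that avoid retro-aldol cleavage and leave the MOM acetal, the benzyl ether and the aryl bromide intact.

Step 8
Reactants: 17 the 2-benzyloxy-1,3-diketone
Product: 19 3-(benzyloxy)-7,8-dimethoxy-5-(methoxymethoxy)-2-(3,4,5-trimethoxyphenyl)-4H-chromen-4-one, via cesium diketonate 18 (not isolated)
Conditions: CuI (10 mol %), 1,10-phenanthroline (20 mol %), Cs2CO3 (2 equiv), 4 Å MS, dry degassed DMF, 90 °C, Ar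
Reagents that add atoms: none
Why: Cs2CO3 converts 17 into the cesium diketonate 18, which binds monovalent copper (CuI/1,10-phenanthroline); the metal, held next to C8a by the ortho acyl group, inserts into the C8a–Br bond, and C–O reductive elimination from the resulting trivalent copper aryl enolate forms O1–C8a. The closest known reaction type is the copper-catalysed intramolecular Ullmann O-arylation of 1-(2-haloaryl)-1,3-diketones to flavones. Ring C closes as a six-membered ring by 6-exo attack of the enolate oxygen on the aryl carbon (exo with respect to the breaking C8a–Br bond), through a seven-membered cupracycle. No stereocentre is formed, and the one at the central carbon of 17 disappears on enolisation. The step needs O- over C-arylation and the correct side of ring A: attack by the central carbon would give a four-membered ring, only the oxygen of the ring B carbonyl can reach C8a, and since the sole leaving group sits at C8a while O5 is capped as its MOM ether, only the 5,7,8-oxygenation pattern can result.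

Step 9
Reactants: 19 the fully protected flavone
Product: 20 3-(benzyloxy)-5-hydroxy-7,8-dimethoxy-2-(3,4,5-trimethoxyphenyl)-4H-chromen-4-one
Conditions: HCl (1.25 M in MeOH), 40 °C
Reagents that add atoms: none
Why: Acid-catalysed transacetalisation transfers the methoxymethyl group to methanol, while benzyl and methyl ethers and the chromone are stable to dilute methanolic HCl; the freed 5-OH is hydrogen-bonded to the C4 carbonyl.

Step 10
Reactants: 20 the 3-O-benzyl flavonol
Product: 21 3,5-dihydroxy-7,8-dimethoxy-2-(3,4,5-trimethoxyphenyl)-4H-chromen-4-one (3,5-dihydroxy-7,8,3',4',5'-pentamethoxyflavone)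
Conditions: H2 (1 atm), 10% Pd/C, EtOAc/MeOH, rt
Reagents that add atoms: none
Why: Heterogeneous palladium-catalysed hydrogenolysis cleaves the benzylic C–O bond, and the tetrasubstituted C2=C3 bond of the vinylogous ester and the aryl methyl ethers should not be reduced at 1 atm and room temperature.

**Compound list**
1 | 3-bromo-4,5-dimethoxybenzaldehyde | COc1cc(C=O)cc(Br)c1OC | starting material
2 | 3-bromo-4,5-dimethoxyphenyl formate | O=COc1cc(Br)c(OC)c(OC)c1 | intermediate (not isolated)
3 | 3-bromo-4,5-dimethoxyphenol | Oc1cc(Br)c(OC)c(OC)c1 | intermediate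
4 | 1-bromo-2,3-dimethoxy-5-(methoxymethoxy)benzene | COCOc1cc(Br)c(OC)c(OC)c1 | intermediate
5 | [2-bromo-3,4-dimethoxy-6-(methoxymethoxy)phenyl]lithium | [Li]c1c(Br)c(OC)c(OC)cc1OCOC | intermediate (not isolated)
6 | lithium [2-bromo-3,4-dimethoxy-6-(methoxymethoxy)phenyl](dimethylamino)methanolate (racemic) | [Li+].[O-]C(N(C)C)c1c(Br)c(OC)c(OC)cc1OCOC | intermediate (not isolated)
7 | 2-bromo-3,4-dimethoxy-6-(methoxymethoxy)benzaldehyde | O=Cc1c(Br)c(OC)c(OC)cc1OCOC | intermediate
8 | benzyloxyacetyl chloride | O=C(Cl)COCc1ccccc1 | starting material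
9 | 2-(benzyloxy)-N-methoxy-N-methylacetamide | CON(C)C(=O)COCc1ccccc1 | intermediate
10 | 5-bromo-1,2,3-trimethoxybenzene | COc1cc(Br)cc(OC)c1OC | starting material
11 | (3,4,5-trimethoxyphenyl)lithium | [Li]c1cc(OC)c(OC)c(OC)c1 | intermediate (not isolated)
12 | lithium 2-(benzyloxy)-1-[methoxy(methyl)amino]-1-(3,4,5-trimethoxyphenyl)ethan-1-olate (racemic) | [Li+].[O-]C(COCc1ccccc1)(N(C)OC)c1cc(OC)c(OC)c(OC)c1 | intermediate (not isolated)
13 | 2-(benzyloxy)-1-(3,4,5-trimethoxyphenyl)ethan-1-one | O=C(COCc1ccccc1)c1cc(OC)c(OC)c(OC)c1 | intermediate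
14 | lithium (Z)-2-(benzyloxy)-1-(3,4,5-trimethoxyphenyl)ethen-1-olate (chelated Z form expected) | [Li+].[O-]/C(=C\OCc1ccccc1)c1cc(OC)c(OC)c(OC)c1 | intermediate (not isolated)
15 | lithium 2-(benzyloxy)-1-[2-bromo-3,4-dimethoxy-6-(methoxymethoxy)phenyl]-3-oxo-3-(3,4,5-trimethoxyphenyl)propan-1-olate (racemic, diastereomer mixture) | [Li+].[O-]C(c1c(Br)c(OC)c(OC)cc1OCOC)C(OCc1ccccc1)C(=O)c1cc(OC)c(OC)c(OC)c1 | intermediate (not isolated)
16 | 2-(benzyloxy)-3-[2-bromo-3,4-dimethoxy-6-(methoxymethoxy)phenyl]-3-hydroxy-1-(3,4,5-trimethoxyphenyl)propan-1-one (racemic, diastereomer mixture) | COCOc1cc(OC)c(OC)c(Br)c1C(O)C(OCc1ccccc1)C(=O)c1cc(OC)c(OC)c(OC)c1 | intermediate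
17 | 2-(benzyloxy)-1-[2-bromo-3,4-dimethoxy-6-(methoxymethoxy)phenyl]-3-(3,4,5-trimethoxyphenyl)propane-1,3-dione (racemic, enolisable) | COCOc1cc(OC)c(OC)c(Br)c1C(=O)C(OCc1ccccc1)C(=O)c1cc(OC)c(OC)c(OC)c1 | intermediate
18 | cesium diketonate of 17 (delocalised, one resonance form drawn, enolate geometry not fixed) | [Cs+].[O-]C(=C(OCc1ccccc1)C(=O)c1c(Br)c(OC)c(OC)cc1OCOC)c1cc(OC)c(OC)c(OC)c1 | intermediate (not isolated)
19 | 3-(benzyloxy)-7,8-dimethoxy-5-(methoxymethoxy)-2-(3,4,5-trimethoxyphenyl)-4H-chromen-4-one | O=c1c(OCc2ccccc2)c(-c2cc(OC)c(OC)c(OC)c2)oc2c(OC)c(OC)cc(OCOC)c12 | intermediate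
20 | 3-(benzyloxy)-5-hydroxy-7,8-dimethoxy-2-(3,4,5-trimethoxyphenyl)-4H-chromen-4-one | O=c1c(OCc2ccccc2)c(-c2cc(OC)c(OC)c(OC)c2)oc2c(OC)c(OC)cc(O)c12 | intermediate
21 | 3,5-dihydroxy-7,8-dimethoxy-2-(3,4,5-trimethoxyphenyl)-4H-chromen-4-one | COc1cc(-c2oc3c(OC)c(OC)cc(O)c3c(=O)c2O)cc(OC)c1OC | target

**Step count**
Total: 10 steps. Longest linear sequence: 8 steps (1, 2, 3, 6, 7, 8, 9, 10); steps 4 and 5 form the second branch.

**Steps most likely to fail**

Step 8. What may go wrong: C–O bond formation at the doubly ortho-substituted, electron-rich C8a–Br is slow, so the fully substituted diketonate is cleaved by retro-Claisen fragmentation or the bromide is reduced off before ring C closes. The fallback sets out from aldehyde 7 and comes back to the route at target 21. It closes ring C on the diketone that lacks the central oxygen, the substrate class on which this copper O-arylation is established, and introduces O3 afterwards.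
- The lithium enolate of commercial 1-(3,4,5-trimethoxyphenyl)ethan-1-one (LiN(SiMe3)2, THF, −78 °C) would add to 7 to give 3-[2-bromo-3,4-dimethoxy-6-(methoxymethoxy)phenyl]-3-hydroxy-1-(3,4,5-trimethoxyphenyl)propan-1-one F1.
- Dess–Martin oxidation would give 1-[2-bromo-3,4-dimethoxy-6-(methoxymethoxy)phenyl]-3-(3,4,5-trimethoxyphenyl)propane-1,3-dione F2.
- CuI, 1,10-phenanthroline and Cs2CO3 in DMF would close it to 7,8-dimethoxy-5-(methoxymethoxy)-2-(3,4,5-trimethoxyphenyl)-4H-chromen-4-one F3.
- Dimethyldioxirane in acetone would epoxidise C2=C3 to the racemic, cis-fused 2,3-epoxy-7,8-dimethoxy-5-(methoxymethoxy)-2-(3,4,5-trimethoxyphenyl)chroman-4-one F4.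
- Catalytic p-toluenesulfonic acid in CH2Cl2 would open the epoxide to 3-hydroxy-7,8-dimethoxy-5-(methoxymethoxy)-2-(3,4,5-trimethoxyphenyl)-4H-chromen-4-one F5.
- Methanolic HCl would then remove the MOM ether to give 21.

Step 3. What may go wrong: the ortho-bromoaryllithium loses LiBr to an aryne or isomerises by bromine migration before it is trapped, or deprotonation occurs in part between OMOM and OMe. The fallback sets out from phenol 3 and comes back at aldehyde 7, and it avoids any aryl anion. Magnesium-mediated ortho-formylation of the free phenol (MgCl2, Et3N, paraformaldehyde, MeCN, reflux) should favour the ortho position that is para to the neighbouring methoxy group, which is the one next to bromine, and give 2-bromo-6-hydroxy-3,4-dimethoxybenzaldehyde F6. MOMCl and K2CO3 in DMF would then give 7.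

Step 6. What may go wrong: the aldol addition reverses at the doubly ortho-substituted aldehyde (retro-aldol on warming or work-up) or stays incomplete for steric reasons. The fallback sets out from bromoarene 4 and Weinreb amide 9 and comes back at diketone 17. Aryllithium 5, generated as in step 3, would be quenched with 9 instead of DMF to give 2-(benzyloxy)-1-[2-bromo-3,4-dimethoxy-6-(methoxymethoxy)phenyl]ethan-1-one F7. Its magnesium enolate, formed under soft enolisation (MgBr2·OEt2, i-Pr2NEt, CH2Cl2), would be C-acylated by commercial 3,4,5-trimethoxybenzoyl chloride in a Claisen-type acylation. This gives 17 directly at the right oxidation level and makes steps 6 and 7 unnecessary.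

**Further compounds**
F1 | step 8 | 3-[2-bromo-3,4-dimethoxy-6-(methoxymethoxy)phenyl]-3-hydroxy-1-(3,4,5-trimethoxyphenyl)propan-1-one (racemic) | COCOc1cc(OC)c(OC)c(Br)c1C(O)CC(=O)c1cc(OC)c(OC)c(OC)c1
F2 | step 8 | 1-[2-bromo-3,4-dimethoxy-6-(methoxymethoxy)phenyl]-3-(3,4,5-trimethoxyphenyl)propane-1,3-dione | COCOc1cc(OC)c(OC)c(Br)c1C(=O)CC(=O)c1cc(OC)c(OC)c(OC)c1
F3 | step 8 | 7,8-dimethoxy-5-(methoxymethoxy)-2-(3,4,5-trimethoxyphenyl)-4H-chromen-4-one | O=c1cc(-c2cc(OC)c(OC)c(OC)c2)oc2c(OC)c(OC)cc(OCOC)c12
F4 | step 8 | 2,3-epoxy-7,8-dimethoxy-5-(methoxymethoxy)-2-(3,4,5-trimethoxyphenyl)chroman-4-one (racemic, cis-fused; one enantiomer drawn) | O=C1c2c(OCOC)cc(OC)c(OC)c2O[C@]2(c3cc(OC)c(OC)c(OC)c3)O[C@H]12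
F5 | step 8 | 3-hydroxy-7,8-dimethoxy-5-(methoxymethoxy)-2-(3,4,5-trimethoxyphenyl)-4H-chromen-4-one | O=c1c(O)c(-c2cc(OC)c(OC)c(OC)c2)oc2c(OC)c(OC)cc(OCOC)c12
F6 | step 3 | 2-bromo-6-hydroxy-3,4-dimethoxybenzaldehyde | O=Cc1c(O)cc(OC)c(OC)c1Br
F7 | step 6 | 2-(benzyloxy)-1-[2-bromo-3,4-dimethoxy-6-(methoxymethoxy)phenyl]ethan-1-one | COCOc1cc(OC)c(OC)c(Br)c1C(=O)COCc1ccccc1
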